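**Retrosynthetic overview** (labdane numbering throughout)

1. The route rests on the C2/C3 cis-diol of ring A (O2 equatorial, O3 axial, both on the face opposite the C10 methyl), which lies between C1 and the gem-dimethyl carbon C4. The C2–C3 bond is the one formed to close ring A.
2. Endgame: C2/C15 diacetate from the 2,3,15-triol; C11–C12 by copper-catalysed coupling of a C11 Grignard reagent with a C12–C15 (E)-allylic bromide; C11 and the C9 stereocentre from a C9 ketone by methylenation and hydroboration.
3. Ring A: SmI2 pinacol cyclisation of a ring B 1,6-dialdehyde whose formyl carbons C2 and C3 sit on trans arms at C10 and C5.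
4. Dialdehyde: (S)-carvone supplies ring B and C5. C10 is made quaternary by methylation, then alkylation with tert-butyl bromoacetate anti to the isopropenyl group. An ester arm is used because an allyl arm would compete with the isopropenyl group in hydroboration and could not be cleaved oxidatively beside the C7=C8 alkene. The isopropenyl group becomes the CMe2–CHO arm.
5. Ring order: ring B comes with carvone; ring A is closed in step 10.

Key step: step 10

Remark: the C9 carbinol centre carried from step 3 to step 12 is drawn as the epimer expected from hydride attack anti to the pseudo-axial C10 methyl; it is erased by the oxidation in step 13, so its epimer would be carried through in the same way.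

**Route**

Step 1
Reactants: 1 (S)-(+)-carvone; 2 methyl iodide
Product: 4 (5S,6R)-6-methylcarvone (methyl trans to isopropenyl; minor C6 epimer carried along), via lithium dienolate of carvone 3 (not isolated)
Conditions: LiN(iPr)2, THF, −78 °C; then MeI, −78 → 0 °C
Reagents that add atoms: none
Why: Kinetic deprotonation at the α' carbon (C6 of carvone, C10 of the target) and SN2 methylation of the cross-conjugated lithium dienolate is a standard enolate alkylation; the new centre is planarised again in step 2, so both epimers are usable.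

Step 2
Reactants: 4 (5S,6R)-6-methylcarvone; 5 tert-butyl bromoacetate
Product: 7 ring B keto ester (C10 methyl cis and CH2CO2tBu arm trans to the C5 isopropenyl group), via lithium enolate of 6-methylcarvone 6 (not isolated)
Conditions: LiN(iPr)2, THF, −78 → 0 °C; then 5, DMPU, −78 → −20 °C
Reagents that add atoms: none
Why: Enolate alkylation in which the reactive α-bromo ester should approach the tetrasubstituted enolate on the face opposite the neighbouring isopropenyl group, setting the quaternary C10 with the two arms trans as the trans-decalin requires.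

Step 3
Reactants: 7 ring B keto ester
Product: 8 diol (C9 allylic alcohol cis to the C10 methyl; C2 primary alcohol)
Conditions: LiAlH4, Et2O, −20 °C → rt; aqueous NaOH work-up
Reagents that add atoms: none
Why: Hydride reduction: LiAlH4 reduces the enone carbonyl in the 1,2 sense and the ester to the primary alcohol, and hydride should enter C9 anti to the pseudo-axial C10 methyl (a centre removed again in step 13).

Step 4
Reactants: 8 diol
Product: 9 bis-TBS ether
Conditions: TBSOTf, 2,6-lutidine, CH2Cl2, −78 → 0 °C
Reagents that add atoms: tert-butyldimethylsilyl triflate, CC(C)(C)[Si](C)(C)OS(=O)(=O)C(F)(F)F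
Why: Silyl ether formation with the silyl triflate and a hindered base protects both the primary alcohol and the hindered allylic C9 alcohol.

Step 5
Reactants: 9 bis-TBS ether
Product: 11 C3 primary alcohol (C4 epimers), via C3 alkyl-9-BBN borane 10 (not isolated)
Conditions: 9-BBN, THF, 0 °C → rt; then NaOH, H2O2, 0 °C → rt
Reagents that add atoms: hydrogen peroxide, OO
Why: Hydroboration–oxidation: 9-BBN should add anti-Markovnikov to the 1,1-disubstituted isopropenyl group and leave the hindered trisubstituted C7=C8 alkene alone; the new C4 centre is removed in step 7.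

Step 6
Reactants: 11 C3 primary alcohol
Product: 12 C3 aldehyde (C4 epimers)
Conditions: Dess–Martin periodinane, NaHCO3, CH2Cl2, 0 °C → rt
Reagents that add atoms: none
Why: Dess–Martin oxidation takes the primary alcohol to the aldehyde under buffered conditions that leave both silyl ethers and the alkene untouched.

Step 7
Reactants: 12 C3 aldehyde; 2 methyl iodide
Product: 14 gem-dimethyl aldehyde (C4 quaternary; bis-TBS ether), via potassium enolate of the aldehyde 13 (not isolated)
Conditions: KOtBu, MeI (excess), THF, 0 °C
Reagents that add atoms: none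
Why: Enolate C-alkylation of an α-branched aldehyde with methyl iodide turns C4 into the gem-dimethyl carbon and makes the C3 aldehyde non-enolisable, both C4 epimers converging through the same enolate.

Step 8
Reactants: 14 gem-dimethyl aldehyde
Product: 15 hydroxy aldehyde (C2–OH free; C9 silyl ether kept)
Conditions: HF·pyridine, pyridine, THF, 0 °C
Reagents that add atoms: none
Why: Selective desilylation: buffered HF·pyridine should cleave the unhindered primary silyl ether far faster than the secondary one flanked by the quaternary C10, and the neopentyl aldehyde is inert to it.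

Step 9
Reactants: 15 hydroxy aldehyde
Product: 16 ring B dialdehyde (C2 and C3 formyl groups; C9 silyl ether)
Conditions: Dess–Martin periodinane, NaHCO3, CH2Cl2, 0 °C → rt; used directly
Reagents that add atoms: none
Why: Dess–Martin oxidation of the primary alcohol gives the second aldehyde under neutral conditions that should not enolise or aldolise the C2 aldehyde.

Step 10
Reactants: 16 ring B dialdehyde
Product: 17 bicyclic 2,3-cis-diol (C2–OH equatorial; C3–OH axial; C9 silyl ether; C7=C8)
Conditions: SmI2 (3 equiv), THF, −78 °C → rt, slow addition of 16; aqueous NaHCO3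
Reagents that add atoms: none
Why: SmI2 (divalent samarium) transfers one electron to the unhindered C2 aldehyde and then to the C3 aldehyde, the oxophilic trivalent samarium bridges the two oxygens, and the C2–C3 bond forms inside this chelate to give a samarium diolate that water releases as the diol. The closest known reaction is the SmI2 pinacol cyclisation of 1,6-dialdehydes to cis-cyclohexane-1,2-diols. Ring A closes as a six-membered chair by coupling of the two ketyl carbons at the ends of arms held trans-diequatorial on C10 and C5 of ring B (exo with respect to both carbonyl groups), which gives the trans-decalin directly. C2 and C3 are the new stereocentres: the samarium bridge holds the oxygens syn and so should give the cis-diol, and of the two cis arrangements only the one with O2 equatorial and O3 axial, both opposite the C10 methyl, avoids a 1,3-diaxial clash of O2 with the axial methyl groups on C10 and C4. The step needs cis over trans selectivity and reaction at the aldehydes only: no HMPA is used so the chelate stays tight and the C7=C8 alkene and allylic silyl ether are not reduced, the C3 aldehyde cannot enolise, and C9 is held as a silyl ether because an enone would be reduced first.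

Step 11
Reactants: 17 bicyclic 2,3-cis-diol
Product: 18 2,3-acetonide (C9 silyl ether)
Conditions: 2,2-dimethoxypropane, pyridinium p-toluenesulfonate (cat.), CH2Cl2, rt
Reagents that add atoms: 2,2-dimethoxypropane, COC(C)(C)OC
Why: Acid-catalysed transacetalisation closes the cis-diol to the five-membered isopropylidene acetal, masking both hydroxyls for the later oxidation and organometallic steps while the silyl ether survives the mild acid.

Step 12
Reactants: 18 2,3-acetonide
Product: 19 C9 allylic alcohol acetonide
Conditions: Bu4NF, THF, 50 °C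
Reagents that add atoms: none
Why: Fluoride-mediated desilylation frees the hindered allylic C9 alcohol, and the acetonide is inert to fluoride.

Step 13
Reactants: 19 C9 allylic alcohol acetonide
Product: 20 enone acetonide (C9 ketone; C7=C8)
Conditions: Dess–Martin periodinane, NaHCO3, CH2Cl2, rt
Reagents that add atoms: none
Why: Dess–Martin oxidation of the allylic alcohol regenerates the C9 enone and erases the C9 carbinol centre.

Step 14
Reactants: 20 enone acetonide
Product: 21 β-hydroxysilane (C9 tertiary carbinol bearing CH2SiMe3; either C9 epimer)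
Conditions: Me3SiCH2Li, THF, −78 → 0 °C; then H2O
Reagents that add atoms: (trimethylsilyl)methyllithium, [Li]C[Si](C)(C)C
Why: First half of a Peterson olefination: the small, hard organolithium should add 1,2 to the hindered enone carbonyl, which has no α hydrogen to lose, and the carbinol configuration is irrelevant.

Step 15
Reactants: 21 β-hydroxysilane
Product: 22 7,9(11)-diene acetonide (exocyclic C9=C11)
Conditions: KH, THF, 0 °C → rt
Reagents that add atoms: none
Why: Peterson elimination: base-induced syn elimination of the potassium β-silyl alkoxide gives the exocyclic methylene under conditions that spare the acetonide.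

Step 16
Reactants: 22 7,9(11)-diene acetonide
Product: 24 C11 primary alcohol (C9–H cis to C5–H; CH2OH equatorial), via C11 alkyl-9-BBN borane 23 (not isolated)
Conditions: 9-BBN, THF, 0 °C → rt; then NaOH, H2O2, 0 °C → rt
Reagents that add atoms: hydrogen peroxide, OO
Why: Hydroboration–oxidation: 9-BBN should add to the terminal C9=C11 bond of the diene with boron on C11 and deliver hydrogen to C9 from the face opposite the axial C10 methyl, setting C9 with the CH2OH arm equatorial and cis to that methyl.

Step 17
Reactants: 24 C11 primary alcohol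
Product: 25 C11 iodide
Conditions: I2, PPh3, imidazole, toluene, 60 °C
Reagents that add atoms: iodine, II
Why: Appel-type iodination converts the primary alcohol to the iodide by SN2 displacement of the alkoxyphosphonium ion, with imidazole buffering the medium so that the acetonide is kept.

Step 18
Reactants: 26 prenol (3-methylbut-2-en-1-ol)
Product: 27 prenyl TBS ether
Conditions: TBSCl, imidazole, DMF, rt
Reagents that add atoms: tert-butyldimethylsilyl chloride, CC(C)(C)[Si](C)(C)Cl
Why: Standard silyl ether formation at a primary allylic alcohol.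

Step 19
Reactants: 27 prenyl TBS ether
Product: 28 (E)-4-(tert-butyldimethylsilyloxy)-2-methylbut-2-en-1-ol
Conditions: SeO2 (cat.), t-BuOOH, CH2Cl2, rt
Reagents that add atoms: tert-butyl hydroperoxide, CC(C)(C)OO (oxygen carried over by catalytic SeO2)
Why: SeO2 allylic oxidation (ene reaction, then [2,3]-sigmatropic shift) should hydroxylate the methyl group trans to the CH2O substituent of the trisubstituted alkene, which fixes the E geometry of the later C13=C14 bond.

Step 20
Reactants: 28 (E)-4-(tert-butyldimethylsilyloxy)-2-methylbut-2-en-1-ol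
Product: 29 (E)-(4-bromo-3-methylbut-2-enyloxy)(tert-butyl)dimethylsilane
Conditions: CBr4, PPh3, CH2Cl2, 0 °C
Reagents that add atoms: carbon tetrabromide, BrC(Br)(Br)Br
Why: Appel bromination of the primary allylic alcohol proceeds by SN2, without allylic transposition or loss of the E geometry.

Step 21
Reactants: 25 C11 iodide; 29 (E)-(4-bromo-3-methylbut-2-enyloxy)(tert-butyl)dimethylsilane
Product: 32 labda-7,13E-diene 2,3-acetonide 15-TBS ether, via C11 alkyllithium 30 (not isolated), via C11 alkylmagnesium bromide 31 (not isolated)
Conditions: t-BuLi (2.1 equiv), Et2O/pentane, −78 °C; MgBr2·OEt2, −78 → −20 °C; then 29, Li2CuCl4 (5 mol %), THF, −78 → 0 °C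
Reagents that add atoms: none
Why: Lithium–iodine exchange and transmetalation give the C11 Grignard reagent, and the Li2CuCl4-catalysed Grignard–allylic bromide coupling should form C11–C12 by substitution at the less hindered primary allyl terminus with the E alkene retained, the silyl ether and acetonide being inert to the organometallics.

Step 22
Reactants: 32 labda-7,13E-diene 2,3-acetonide 15-TBS ether
Product: 33 labda-7,13E-diene-2,3,15-triol
Conditions: AcOH/THF/H2O (3:1:1), 45 °C
Reagents that add atoms: none
Why: Acid-catalysed deprotection: aqueous acetic acid should hydrolyse the primary silyl ether and the isopropylidene acetal in one operation without isomerising the two trisubstituted alkenes.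

Step 23
Reactants: 33 labda-7,13E-diene-2,3,15-triol
Product: 34 CNP0254679.1 (2,15-diacetate of the triol; C3–OH free)
Conditions: Ac2O (2.3 equiv), pyridine, CH2Cl2, 0 °C → rt, no DMAP
Reagents that add atoms: acetic anhydride, CC(=O)OC(C)=O
Why: Rate-controlled selective acetylation: a limited amount of anhydride should esterify the primary allylic C15 hydroxyl and the unhindered equatorial C2 hydroxyl, while the axial C3 hydroxyl beside the gem-dimethyl carbon is expected to react much more slowly.

**Compound list**

1 | (S)-(+)-carvone | CC1=CC[C@@H](CC1=O)C(C)=C | starting material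
2 | methyl iodide | CI | starting material
3 | lithium dienolate of carvone (enolised toward C6, carvone numbering) | CC1=CC[C@@H](C=C1O[Li])C(C)=C | intermediate
4 | (5S,6R)-6-methylcarvone, methyl trans to isopropenyl (C6 epimer formed alongside converges in step 2) | C[C@H]1C(=O)C(C)=CC[C@@H]1C(C)=C | intermediate
5 | tert-butyl bromoacetate | CC(C)(C)OC(=O)CBr | starting material
6 | lithium enolate of 6-methylcarvone | CC1=CC[C@@H](C(C)=C1O[Li])C(C)=C | intermediate
7 | ring B keto ester: C10 quaternary with methyl cis and CH2CO2tBu trans to the C5 isopropenyl group, C9 ketone, C7=C8 | CC(C)(C)OC(=O)C[C@@]1(C)C(=O)C(C)=CC[C@@H]1C(C)=C | intermediate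
8 | diol: C9 allylic alcohol (OH cis to C10 methyl) and C2 primary alcohol | OCC[C@@]1(C)[C@H](O)C(C)=CC[C@@H]1C(C)=C | intermediate
9 | bis-TBS ether of 8 | CC(C)(C)[Si](C)(C)OCC[C@@]1(C)[C@H](O[Si](C)(C)C(C)(C)C)C(C)=CC[C@@H]1C(C)=C | intermediate
10 | C3 alkyl-9-BBN borane (C4 epimers) | CC(C)(C)[Si](C)(C)OCC[C@@]1(C)[C@H](O[Si](C)(C)C(C)(C)C)C(C)=CC[C@@H]1C(C)CB3C4CCCC3CCC4 | intermediate
11 | C3 primary alcohol (C4 epimers, C4 left undefined) | CC(C)(C)[Si](C)(C)OCC[C@@]1(C)[C@H](O[Si](C)(C)C(C)(C)C)C(C)=CC[C@@H]1C(C)CO | intermediate
12 | C3 aldehyde (C4 epimers, C4 left undefined) | CC(C)(C)[Si](C)(C)OCC[C@@]1(C)[C@H](O[Si](C)(C)C(C)(C)C)C(C)=CC[C@@H]1C(C)C=O | intermediate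
13 | potassium enolate of aldehyde 12 | CC(C)(C)[Si](C)(C)OCC[C@@]1(C)[C@H](O[Si](C)(C)C(C)(C)C)C(C)=CC[C@@H]1C(C)=CO[K] | intermediate
14 | gem-dimethyl aldehyde (C4 quaternary, C3 formyl), bis-TBS ether | CC(C)(C)[Si](C)(C)OCC[C@@]1(C)[C@H](O[Si](C)(C)C(C)(C)C)C(C)=CC[C@@H]1C(C)(C)C=O | intermediate
15 | hydroxy aldehyde: C2–OH free, C3 formyl, C9 silyl ether | OCC[C@@]1(C)[C@H](O[Si](C)(C)C(C)(C)C)C(C)=CC[C@@H]1C(C)(C)C=O | intermediate
16 | ring B dialdehyde: C2 formyl on the C10 arm, C3 formyl on the C5 arm, arms trans, C9 silyl ether | O=CC[C@@]1(C)[C@H](O[Si](C)(C)C(C)(C)C)C(C)=CC[C@@H]1C(C)(C)C=O | intermediate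
17 | bicyclic 2,3-cis-diol: trans-decalin, C2–OH equatorial and C3–OH axial on the face opposite the C10 methyl, C9 silyl ether, C7=C8 | CC1=CC[C@@H]2C(C)(C)[C@@H](O)[C@@H](O)C[C@@]2(C)[C@@H]1O[Si](C)(C)C(C)(C)C | intermediate
18 | 2,3-acetonide of 17 | CC1=CC[C@@H]2C(C)(C)[C@@H](OC3(C)C)[C@@H](O3)C[C@@]2(C)[C@@H]1O[Si](C)(C)C(C)(C)C | intermediate
19 | C9 allylic alcohol acetonide | CC1=CC[C@@H]2C(C)(C)[C@@H](OC3(C)C)[C@@H](O3)C[C@@]2(C)[C@@H]1O | intermediate
20 | enone acetonide (C9 ketone, C7=C8) | CC1=CC[C@@H]2C(C)(C)[C@@H](OC3(C)C)[C@@H](O3)C[C@@]2(C)C1=O | intermediate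
21 | β-hydroxysilane: C9 tertiary carbinol bearing CH2SiMe3 (C9 undefined) | CC1=CC[C@@H]2C(C)(C)[C@@H](OC3(C)C)[C@@H](O3)C[C@@]2(C)C1(O)C[Si](C)(C)C | intermediate
22 | 7,9(11)-diene acetonide | CC1=CC[C@@H]2C(C)(C)[C@@H](OC3(C)C)[C@@H](O3)C[C@@]2(C)C1=C | intermediate
23 | C11 alkyl-9-BBN borane | CC1=CC[C@@H]2C(C)(C)[C@@H](OC3(C)C)[C@@H](O3)C[C@@]2(C)[C@@H]1CB4C5CCCC4CCC5 | intermediate
24 | C11 primary alcohol acetonide (C9–H cis to C5–H, CH2OH cis to C10 methyl) | CC1=CC[C@@H]2C(C)(C)[C@@H](OC3(C)C)[C@@H](O3)C[C@@]2(C)[C@@H]1CO | intermediate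
25 | C11 iodide acetonide | CC1=CC[C@@H]2C(C)(C)[C@@H](OC3(C)C)[C@@H](O3)C[C@@]2(C)[C@@H]1CI | intermediate
26 | prenol (3-methylbut-2-en-1-ol) | CC(C)=CCO | starting material
27 | prenyl TBS ether | CC(C)=CCO[Si](C)(C)C(C)(C)C | intermediate
28 | (E)-4-(tert-butyldimethylsilyloxy)-2-methylbut-2-en-1-ol | OC/C(C)=C/CO[Si](C)(C)C(C)(C)C | intermediate
29 | (E)-(4-bromo-3-methylbut-2-enyloxy)(tert-butyl)dimethylsilane | BrC/C(C)=C/CO[Si](C)(C)C(C)(C)C | intermediate
30 | C11 alkyllithium | CC1=CC[C@@H]2C(C)(C)[C@@H](OC3(C)C)[C@@H](O3)C[C@@]2(C)[C@@H]1C[Li] | intermediate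
31 | C11 alkylmagnesium bromide | CC1=CC[C@@H]2C(C)(C)[C@@H](OC3(C)C)[C@@H](O3)C[C@@]2(C)[C@@H]1C[Mg]Br | intermediate
32 | labda-7,13E-diene 2,3-acetonide 15-TBS ether | CC1=CC[C@@H]2C(C)(C)[C@@H](OC3(C)C)[C@@H](O3)C[C@@]2(C)[C@@H]1CC/C(C)=C/CO[Si](C)(C)C(C)(C)C | intermediate
33 | labda-7,13E-diene-2,3,15-triol (2,3-cis-diol opposite the C10 methyl) | CC1=CC[C@@H]2C(C)(C)[C@@H](O)[C@@H](O)C[C@@]2(C)[C@@H]1CC/C(C)=C/CO | intermediate
34 | CNP0254679.1, the 2,15-diacetate | CC(=O)OC/C=C(\C)CC[C@@H]1C(C)=CC[C@@H]2C(C)(C)[C@@H](O)[C@@H](OC(C)=O)C[C@@]12C | target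

**Step count and risks**

Total step count: 23. Longest linear sequence: 20 steps (steps 1–17 and 21–23, from carvone); the side-chain bromide takes 3 steps (18–20).

Steps most likely to fail:

Step 10. The coupling may pass through an open, non-chelated transition state and lose cis/trans control, or the aldehydes may simply be reduced to the 1,6-diol. Fallback: from dialdehyde 16, McMurry coupling (TiCl3(DME)1.5, Zn(Cu), DME, reflux) would deoxygenate both carbonyls to the ring A olefin F1 with a C2=C3 bond. Bu4NF would then free the C9 allylic alcohol F2, and Dess–Martin oxidation would give the dienone F3, in which only the C2=C3 bond is electron-rich. OsO4 (cat.) with N-methylmorpholine N-oxide should add from the face opposite the axial C10 and C4 methyl groups to give the cis-diol enone F4. 2,2-Dimethoxypropane with pyridinium p-toluenesulfonate then returns the route to enone acetonide 20.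

Step 21. The copper intermediate may couple at the γ carbon of the allyl system (allylic transposition to a branched terminal alkene), or the organometallic may be lost by protonation or homocoupling. Fallback: from iodide 25, the dianion of methyl acetoacetate (NaH, then n-BuLi, THF, 0 °C) would be alkylated at its terminal carbon to give the β-keto ester F5, with C11 now the electrophile. NaH and ClP(O)(OEt)2 in Et2O would give the (Z)-enol phosphate F6. Me2CuLi replaces the phosphate with retention to give the (E)-β-methyl enoate F7, and iBu2AlH reduces it to the allylic alcohol F8. Aqueous acetic acid then removes the acetonide and the route is rejoined at triol 33.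

Step 7. O-methylation of the hindered enolate or aldol self-condensation may outrun C-methylation at a carbon that becomes quaternary next to C5. Fallback: from aldehyde 12, Pinnick oxidation (NaClO2, NaH2PO4, 2-methyl-2-butene) would give the carboxylic acid F9, and Me3SiCHN2 its methyl ester F10. LiN(iPr)2 and MeI would give the α,α-dimethyl ester F11, since ester enolates alkylate on carbon. LiAlH4 reduces it to the neopentyl alcohol F12, and Dess–Martin oxidation comes back to aldehyde 14.

**Further compounds**

F1 | step 10 | ring A olefin (C2=C3) with C9 silyl ether | CC1=CC[C@@H]2C(C)(C)C=CC[C@@]2(C)[C@@H]1O[Si](C)(C)C(C)(C)C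
F2 | step 10 | C9 allylic alcohol of the 2,7-diene | CC1=CC[C@@H]2C(C)(C)C=CC[C@@]2(C)[C@@H]1O
F3 | step 10 | dienone (C9 ketone, C2=C3, C7=C8) | CC1=CC[C@@H]2C(C)(C)C=CC[C@@]2(C)C1=O
F4 | step 10 | 2,3-cis-diol enone | CC1=CC[C@@H]2C(C)(C)[C@@H](O)[C@@H](O)C[C@@]2(C)C1=O
F5 | step 21 | β-keto ester (C13 ketone, C15 methyl ester) acetonide | CC1=CC[C@@H]2C(C)(C)[C@@H](OC3(C)C)[C@@H](O3)C[C@@]2(C)[C@@H]1CCC(=O)CC(=O)OC
F6 | step 21 | (Z)-enol diethyl phosphate | CC1=CC[C@@H]2C(C)(C)[C@@H](OC3(C)C)[C@@H](O3)C[C@@]2(C)[C@@H]1CC/C(OP(=O)(OCC)OCC)=C/C(=O)OC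
F7 | step 21 | (E)-β-methyl enoate (C15 methyl ester) acetonide | CC1=CC[C@@H]2C(C)(C)[C@@H](OC3(C)C)[C@@H](O3)C[C@@]2(C)[C@@H]1CC/C(C)=C/C(=O)OC
F8 | step 21 | C15 allylic alcohol acetonide | CC1=CC[C@@H]2C(C)(C)[C@@H](OC3(C)C)[C@@H](O3)C[C@@]2(C)[C@@H]1CC/C(C)=C/CO
F9 | step 7 | C3 carboxylic acid (C4 epimers) | CC(C)(C)[Si](C)(C)OCC[C@@]1(C)[C@H](O[Si](C)(C)C(C)(C)C)C(C)=CC[C@@H]1C(C)C(=O)O
F10 | step 7 | C3 methyl ester (C4 epimers) | CC(C)(C)[Si](C)(C)OCC[C@@]1(C)[C@H](O[Si](C)(C)C(C)(C)C)C(C)=CC[C@@H]1C(C)C(=O)OC
F11 | step 7 | α,α-dimethyl methyl ester | CC(C)(C)[Si](C)(C)OCC[C@@]1(C)[C@H](O[Si](C)(C)C(C)(C)C)C(C)=CC[C@@H]1C(C)(C)C(=O)OC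
F12 | step 7 | neopentyl C3 alcohol | CC(C)(C)[Si](C)(C)OCC[C@@]1(C)[C@H](O[Si](C)(C)C(C)(C)C)C(C)=CC[C@@H]1C(C)(C)CO
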